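## Retrosynthetic overview

1. Target ⇐ (R)-epoxide of the side-chain alkene: HBr opening, then a stereospecific 1,2-bromine shift with chloride capture gives the (S)-CHBr–CMe2Cl unit.
2. C2–CH2 bond ⇐ Ni-catalysed decarboxylative C(sp3)–C(sp3) coupling of an oxanorbornane redox-active ester with the (S)-vinylcarbinol alkylzinc; exo attack sets C2.
3. C3 quaternary centre ⇐ exo conjugate methylation of a 2-formyl-oxanorbornene; the C3 side chain ⇐ Pd Negishi coupling on a vinyl bromide.
4. Ring formation is a single event: a catalytic asymmetric Diels–Alder of 2-methylfuran with a 3-bromopropioloyl imide builds both rings of the 7-oxabicyclo[2.2.1]heptane; diimide then saturates C5=C6.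
5. Side-chain fragment ⇐ but-3-yn-1-ol by Zr carboalumination, Sharpless epoxidation and epoxy-iodide → tertiary allylic alcohol transposition.

Assumption: organozinc reagents made in situ from numbered halides count inside the coupling step, and the ligand antipode in Step 3 is whichever gives (1R,4S)-6 (to be confirmed by X-ray).

## Route

**Step 1**
Reactants: 1 propiolic acid; 2 1,3-oxazolidin-2-one
Product: 3 3-(prop-2-ynoyl)-1,3-oxazolidin-2-one
Conditions: DCC, DMAP (cat.), CH2Cl2, 0 °C → rt
Reagents that add atoms: none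
Why: Steglich-type N-acylation gives the bidentate ynoyl imide needed for two-point metal binding; no stereocentre.

**Step 2**
Reactants: 3
Product: 4 3-(3-bromoprop-2-ynoyl)-1,3-oxazolidin-2-one
Conditions: NBS, AgNO3 (10 mol %), acetone, rt, dark
Reagents that add atoms: N-bromosuccinimide, O=C1CCC(=O)N1Br
Why: Ag(I)-catalysed electrophilic bromination of a terminal alkyne (silver acetylide + NBS), standard for propiolic acid derivatives.

**Step 3**
Reactants: 4; 5 2-methylfuran
Product: 6 3-{[(1R,4S)-3-bromo-1-methyl-7-oxabicyclo[2.2.1]hepta-2,5-dien-2-yl]carbonyl}-1,3-oxazolidin-2-one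
Conditions: [Cu(t-Bu-box)](SbF6)2 (10 mol %, ligand antipode chosen for the (1R,4S) configuration), 5 (3 equiv), 4 Å MS, CH2Cl2, −40 °C
Reagents that add atoms: none
Why: Proposed new method: a Cu(II)–bis(oxazoline)-catalysed enantioselective Diels–Alder of a furan with a 3-haloynoyl imide. The imide chelates square-planar Cu(II), which lowers the LUMO of the ynoyl π-system perpendicular to the chelate plane while a tert-butyl group blocks one face; the more nucleophilic C5 of 2-methylfuran bonds to the bromine-bearing β-carbon in an asynchronous [4+2], so the acyl carbon ends up next to the methyl bridgehead and both bridgehead stereocentres (1R,4S) are set together, with the uncatalysed background negligible at −40 °C. The closest known reactions are the Cu–box Diels–Alder of furan with acryloyl oxazolidinone and the uncatalysed, regioselective Diels–Alder of 2-methylfuran with 3-bromopropiolates.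

**Step 4**
Reactants: 6
Product: 7 3-{[(1R,4S)-3-bromo-1-methyl-7-oxabicyclo[2.2.1]hept-2-en-2-yl]carbonyl}-1,3-oxazolidin-2-one
Conditions: KO2CN=NCO2K, AcOH, CH2Cl2/MeOH, 0 °C → rt
Reagents that add atoms: none
Why: Diimide reduction is selective for the strained disubstituted C5=C6 bond over the tetrasubstituted bromoalkene and the C–Br bond, and it removes the retro-Diels–Alder pathway that could erode ee.

**Step 5**
Reactants: 7; 8 5-bromo-2-methylpent-2-ene
Product: 9 3-{[(1R,4S)-1-methyl-3-(4-methylpent-3-en-1-yl)-7-oxabicyclo[2.2.1]hept-2-en-2-yl]carbonyl}-1,3-oxazolidin-2-one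
Conditions: 8, Zn dust, LiCl, THF, 50 °C (→ RZnBr); then 7, Pd(dppf)Cl2 (5 mol %), THF, rt
Reagents that add atoms: none
Why: Negishi sp2–sp3 cross-coupling; the β-bromo-enoyl C–Br bond adds readily to Pd(0), the alkylzinc tolerates the imide, and dppf favours reductive elimination over β-hydride elimination.

**Step 6**
Reactants: 9
Product: 10 [(1R,4S)-1-methyl-3-(4-methylpent-3-en-1-yl)-7-oxabicyclo[2.2.1]hept-2-en-2-yl]methanol
Conditions: DIBAL-H, CH2Cl2, −78 → 0 °C
Reagents that add atoms: none
Why: DIBAL-H 1,2-reduction of the N-acyl oxazolidinone releases the auxiliary and gives the primary allylic alcohol without touching either alkene.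

**Step 7**
Reactants: 10
Product: 11 (1R,4S)-1-methyl-3-(4-methylpent-3-en-1-yl)-7-oxabicyclo[2.2.1]hept-2-ene-2-carbaldehyde
Conditions: MnO2, CH2Cl2, rt
Reagents that add atoms: none
Why: MnO2 allylic oxidation gives the enal, a much better conjugate acceptor than an ester for making the quaternary centre.

**Step 8**
Reactants: 11
Product: 12 (1R,3S,4S)-1,3-dimethyl-3-(4-methylpent-3-en-1-yl)-7-oxabicyclo[2.2.1]heptane-2-carbaldehyde (mixture of C2 epimers)
Conditions: Me2CuLi (MeLi, CuI), TMSCl, THF, −78 → −30 °C; then 1 M HCl, THF, 0 °C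
Reagents that add atoms: methyllithium (as Me2CuLi), [Li]C
Why: Gilman cuprate/TMSCl conjugate addition driven by strain release; methyl adds to C3 from the exo face (syn to the oxygen bridge, away from the C5–C6 bridge), giving the (3S) quaternary centre with the side chain endo, and the silyl enol ether avoids β-alkoxide ring-opening (the C2 epimers converge in Step 20).

**Step 9**
Reactants: 12
Product: 13 (1R,3S,4S)-1,3-dimethyl-3-(4-methylpent-3-en-1-yl)-7-oxabicyclo[2.2.1]heptane-2-carboxylic acid (C2 epimers)
Conditions: NaClO2, NaH2PO4, 2-methyl-2-butene, t-BuOH/H2O, 0 °C → rt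
Reagents that add atoms: sodium chlorite, [Na+].[O-]Cl=O
Why: Pinnick oxidation works on hindered aldehydes under buffered acid, and 2-methyl-2-butene scavenges HOCl so the trisubstituted alkene survives.

**Step 10**
Reactants: 13
Product: 14 (1R,3S,4S)-3-{2-[(2R)-3,3-dimethyloxiran-2-yl]ethyl}-1,3-dimethyl-7-oxabicyclo[2.2.1]heptane-2-carboxylic acid (C2 epimers)
Conditions: D-fructose-derived Shi ketone (30 mol %), Oxone, K2CO3, Bu4NHSO4, MeCN/DMM/aq. borate buffer, 0 °C
Reagents that add atoms: Oxone (KHSO5), [K+].[O-]S(=O)(=O)OO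
Why: Shi asymmetric epoxidation; the dioxirane reacts only with the electron-rich trisubstituted alkene and reagent control sets the (R) epoxide carbon that later becomes C–Br, and it also masks the alkene that would otherwise trap the C2 radical of Step 20 by 5-exo cyclisation.

**Step 11**
Reactants: 14
Product: 15 1,3-dioxoisoindolin-2-yl ester of 14 (redox-active ester, C2 epimers)
Conditions: N-hydroxyphthalimide, DIC, DMAP (cat.), CH2Cl2, rt
Reagents that add atoms: N-hydroxyphthalimide, O=C1c2ccccc2C(=O)N1O
Why: Carbodiimide (Steglich) esterification activates the hindered carboxyl as the N-acyloxyphthalimide without touching the epoxide.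

**Step 12**
Reactants: 16 but-3-yn-1-ol
Product: 17 1-[(but-3-yn-1-yloxy)methyl]-4-methoxybenzene
Conditions: NaH, PMBCl, Bu4NI (cat.), THF/DMF, 0 °C → rt
Reagents that add atoms: 4-methoxybenzyl chloride, COc1ccc(CCl)cc1
Why: Williamson etherification; NaH forms the alkoxide, not the acetylide.

**Step 13**
Reactants: 17
Product: 18 (2E)-5-[(4-methoxybenzyl)oxy]-3-methylpent-2-en-1-ol
Conditions: Me3Al, Cp2ZrCl2 (25 mol %), CH2Cl2, 0 °C → rt; then n-BuLi, (CH2O)n, THF, −78 °C → rt
Reagents that add atoms: trimethylaluminium, C[Al](C)C; formaldehyde (paraformaldehyde), C=O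
Why: Negishi Zr-catalysed carboalumination (syn methylalumination, Al at the terminus) and trapping of the alkenyl alanate with formaldehyde give the (E)-trisubstituted allylic alcohol stereospecifically.

**Step 14**
Reactants: 18
Product: 19 [(2S,3S)-3-{2-[(4-methoxybenzyl)oxy]ethyl}-3-methyloxiran-2-yl]methanol
Conditions: Ti(OiPr)4 (10 mol %), L-(+)-DET (12 mol %), t-BuOOH, 4 Å MS, CH2Cl2, −20 °C
Reagents that add atoms: tert-butyl hydroperoxide, CC(C)(C)OO
Why: Sharpless asymmetric epoxidation; L-(+)-DET gives the (2S,3S) epoxide from this (E)-allylic alcohol (same sense as geraniol), which fixes the future carbinol carbon.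

**Step 15**
Reactants: 19
Product: 20 (2R,3S)-2-(iodomethyl)-3-{2-[(4-methoxybenzyl)oxy]ethyl}-3-methyloxirane (same geometry as 19)
Conditions: I2, PPh3, imidazole, CH2Cl2, 0 °C
Reagents that add atoms: iodine, II
Why: Appel-type iodination of the primary alcohol under buffered conditions leaves the epoxide intact.

**Step 16**
Reactants: 20
Product: 21 (3S)-5-[(4-methoxybenzyl)oxy]-3-methylpent-1-en-3-ol
Conditions: Zn dust, AcOH (cat.), EtOH, 60 °C
Reagents that add atoms: none
Why: Zinc-mediated reductive elimination of the 2,3-epoxy iodide opens the epoxide to the tertiary allylic alcohol; the C3–O bond is not broken, so the (S) vinyl carbinol results.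

**Step 17**
Reactants: 21
Product: 22 triethyl{[(3S)-5-[(4-methoxybenzyl)oxy]-3-methylpent-1-en-3-yl]oxy}silane
Conditions: TESOTf, 2,6-lutidine, CH2Cl2, −78 → 0 °C
Reagents that add atoms: triethylsilyl triflate, CC[Si](CC)(CC)OS(=O)(=O)C(F)(F)F
Why: Silylation of the tertiary alcohol with the reactive triflate; TES survives the coupling and halide steps and leaves with fluoride at the end.

**Step 18**
Reactants: 22
Product: 23 (3S)-3-methyl-3-[(triethylsilyl)oxy]pent-4-en-1-ol
Conditions: DDQ, CH2Cl2/pH 7 buffer, 0 °C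
Reagents that add atoms: none
Why: Oxidative PMB cleavage is orthogonal to the silyl ether and the vinyl group.

**Step 19**
Reactants: 23
Product: 24 triethyl{[(3S)-5-iodo-3-methylpent-1-en-3-yl]oxy}silane
Conditions: I2, PPh3, imidazole, CH2Cl2, 0 °C
Reagents that add atoms: iodine, II
Why: Appel-type iodination gives the primary iodide needed for the organozinc.

**Step 20**
Reactants: 15; 24
Product: 25 triethyl{[(3S)-5-[(1R,2S,3S,4S)-3-{2-[(2R)-3,3-dimethyloxiran-2-yl]ethyl}-1,3-dimethyl-7-oxabicyclo[2.2.1]heptan-2-yl]-3-methylpent-1-en-3-yl]oxy}silane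
Conditions: 24, Mg, THF; ZnCl2 (0.5 equiv) (→ R2Zn); then 15, NiCl2·glyme (20 mol %), 4,4′-di-tert-butyl-2,2′-bipyridine (40 mol %), THF/DMF, rt
Reagents that add atoms: none
Why: Ni-catalysed decarboxylative alkyl–alkyl (Negishi-type) coupling of a redox-active ester; single-electron reduction releases CO2 and a C2 radical, and Ni forms the C2–CH2 bond on the exo face (syn to the oxygen bridge, anti to the endo chain and the C5–C6 bridge), so both C2 epimers converge on (2S).

**Step 21**
Reactants: 25
Product: 26 (3R)-2-bromo-5-[(1R,2S,3S,4S)-1,3-dimethyl-2-{(3S)-3-methyl-3-[(triethylsilyl)oxy]pent-4-en-1-yl}-7-oxabicyclo[2.2.1]heptan-3-yl]-2-methylpentan-3-ol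
Conditions: HBr (1.1 equiv, from TMSBr/MeOH), CH2Cl2, −78 °C; NaHCO3 quench
Reagents that add atoms: hydrogen bromide, Br
Why: Acid-promoted Markovnikov opening of a trisubstituted epoxide; bromide attacks the tertiary carbon and the secondary C–O stereocentre is kept as the (R) alcohol.

**Step 22**
Reactants: 26
Product: 27 triethylsilyl ether of the target
Conditions: SOCl2, pyridine, CH2Cl2, −20 → 0 °C
Reagents that add atoms: thionyl chloride, O=S(Cl)Cl
Why: Neighbouring-group substitution: the adjacent bromine displaces the chlorosulfite with inversion at the secondary carbon and chloride opens the bromonium ion at the tertiary carbon, a stereospecific 1,2-bromine shift giving the (S) secondary bromide and the tertiary chloride.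

**Step 23**
Reactants: 27
Product: 28 (3S)-5-[(1R,2S,3S,4S)-3-[(3S)-3-bromo-4-chloro-4-methylpentyl]-1,3-dimethyl-7-oxabicyclo[2.2.1]heptan-2-yl]-3-methylpent-1-en-3-ol
Conditions: HF·pyridine, pyridine, THF, 0 °C
Reagents that add atoms: none
Why: Buffered, non-basic fluoride desilylation removes the tertiary TES ether without eliminating or ionising the bromochloride.

## Compound list

1 | propiolic acid | C#CC(=O)O | starting material
2 | 1,3-oxazolidin-2-one | O=C1NCCO1 | starting material
3 | 3-(prop-2-ynoyl)-1,3-oxazolidin-2-one | C#CC(=O)N1CCOC1=O | intermediate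
4 | 3-(3-bromoprop-2-ynoyl)-1,3-oxazolidin-2-one | BrC#CC(=O)N1CCOC1=O | intermediate
5 | 2-methylfuran | Cc1ccco1 | starting material
6 | (1R,4S)-bromo-oxanorbornadiene imide | O=C(C1=C(Br)[C@@H]2C=C[C@@]1(C)O2)N3CCOC3=O | intermediate
7 | (1R,4S)-bromo-oxanorbornene imide | O=C(C1=C(Br)[C@@H]2CC[C@@]1(C)O2)N3CCOC3=O | intermediate
8 | 5-bromo-2-methylpent-2-ene | CC(C)=CCCBr | starting material
9 | (1R,4S)-3-(4-methylpent-3-enyl) oxanorbornene imide | O=C(C1=C(CCC=C(C)C)[C@@H]2CC[C@@]1(C)O2)N3CCOC3=O | intermediate
10 | (1R,4S)-allylic alcohol | OCC1=C(CCC=C(C)C)[C@@H]2CC[C@@]1(C)O2 | intermediate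
11 | (1R,4S)-enal | O=CC1=C(CCC=C(C)C)[C@@H]2CC[C@@]1(C)O2 | intermediate
12 | (1R,3S,4S)-aldehyde, C2 epimers | O=CC1[C@](C)(CCC=C(C)C)[C@@H]2CC[C@@]1(C)O2 | intermediate
13 | (1R,3S,4S)-acid, C2 epimers | OC(=O)C1[C@](C)(CCC=C(C)C)[C@@H]2CC[C@@]1(C)O2 | intermediate
14 | (1R,3S,4S)-(R)-epoxy acid, C2 epimers | OC(=O)C1[C@](C)(CC[C@H]3OC3(C)C)[C@@H]2CC[C@@]1(C)O2 | intermediate
15 | N-acyloxyphthalimide of 14 | O=C(ON3C(=O)c4ccccc4C3=O)C1[C@](C)(CC[C@H]5OC5(C)C)[C@@H]2CC[C@@]1(C)O2 | intermediate
16 | but-3-yn-1-ol | C#CCCO | starting material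
17 | but-3-ynyl PMB ether | C#CCCOCc1ccc(OC)cc1 | intermediate
18 | (2E)-5-(PMB-oxy)-3-methylpent-2-en-1-ol | OC/C=C(\C)CCOCc1ccc(OC)cc1 | intermediate
19 | (2S,3S)-epoxy alcohol | OC[C@H]2[C@@](C)(O2)CCOCc1ccc(OC)cc1 | intermediate
20 | (2R,3S)-epoxy iodide | IC[C@H]2[C@@](C)(O2)CCOCc1ccc(OC)cc1 | intermediate
21 | (3S)-5-(PMB-oxy)-3-methylpent-1-en-3-ol | C=C[C@@](C)(O)CCOCc1ccc(OC)cc1 | intermediate
22 | TES ether of 21 | C=C[C@@](C)(O[Si](CC)(CC)CC)CCOCc1ccc(OC)cc1 | intermediate
23 | (3S)-3-methyl-3-(TES-oxy)pent-4-en-1-ol | C=C[C@@](C)(O[Si](CC)(CC)CC)CCO | intermediate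
24 | (3S)-5-iodo-3-methyl-3-(TES-oxy)pent-1-ene | C=C[C@@](C)(O[Si](CC)(CC)CC)CCI | intermediate
25 | coupled (1R,2S,3S,4S) epoxide, TES ether | C=C[C@@](C)(O[Si](CC)(CC)CC)CC[C@H]1[C@](C)(CC[C@H]3OC3(C)C)[C@@H]2CC[C@@]1(C)O2 | intermediate
26 | (3R)-hydroxy tertiary bromide, TES ether | C=C[C@@](C)(O[Si](CC)(CC)CC)CC[C@H]1[C@](C)(CC[C@@H](O)C(C)(C)Br)[C@@H]2CC[C@@]1(C)O2 | intermediate
27 | TES ether of the target | C=C[C@@](C)(O[Si](CC)(CC)CC)CC[C@H]1[C@](C)(CC[C@H](Br)C(C)(C)Cl)[C@@H]2CC[C@@]1(C)O2 | intermediate
28 | (3S)-5-[(1R,2S,3S,4S)-3-[(3S)-3-bromo-4-chloro-4-methylpentyl]-1,3-dimethyl-7-oxabicyclo[2.2.1]heptan-2-yl]-3-methylpent-1-en-3-ol | C=C[C@@](C)(O)CC[C@H]1[C@](C)(CC[C@H](Br)C(C)(C)Cl)[C@@H]2CC[C@@]1(C)O2 | target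

## Totals and risks

Total steps: 23.
Longest linear sequence: 15 (Steps 1–11, then 20–23); 15/23 = 0.65.

Three steps most likely to fail:

1. **Step 3 (proposed new method).** Risks are low ee, Friedel–Crafts addition of the furan, or Lewis-acid aromatisation of the oxanorbornadiene. Fallback (known chemistry): run the uncatalysed thermal Diels–Alder (toluene, 60–80 °C) with the (S)-4-benzyl-oxazolidinone analogue of 4, reduce with diimide, and separate the two diastereomeric adducts by crystallisation or chromatography (or resolve rac-7 by preparative chiral SFC). The auxiliary leaves in Step 6, so the rest of the route is unchanged.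

2. **Step 20 (Ni decarboxylative coupling).** C2 is flanked by two fully substituted carbons, the exo alkyl–Ni could undergo β-oxygen elimination, and the epoxide may not tolerate zinc salts. Fallback: photoredox decarboxylative Giese addition of acid 14 to methyl vinyl ketone (exo C2–CH2CH2COCH3), then build the carbinol linearly by Horner–Wadsworth–Emmons, DIBAL, Sharpless epoxidation, I2/PPh3, Zn and TESOTf (the chemistry of Steps 14–17) to reach 25.

3. **Step 22 (1,2-bromine shift).** Chloride attack at the secondary carbon or elimination would give constitutional isomers. Fallback: treat epoxide 25 with Ph3PBr2 to give the anti-dibromide (inversion at the secondary carbon gives (S)-CHBr), then exchange only the tertiary bromide for chloride by neighbouring-bromine-assisted ionisation (Et4NCl, HFIP).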